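**Assumptions.** (i) Target = (3R)-7,2′,4′-trihydroxy-8,3′-diprenylisoflavan, C25H30O4. CIP analysis of the SMILES gives R at C3. (ii) The (R)-diarylprolinol silyl ether is assumed to give the (3R)-aldehyde adduct, by analogy with enamine face-shielding in related α-functionalisations. The sense of induction must be confirmed by HPLC and optical rotation, and the catalyst enantiomer swapped if it is the opposite.

## Retrosynthesis
- Target ⇒ (3R)-3-aryl-chroman-2-ol (lactol **16**) by ionic deoxygenation at C2, then MOM removal.
- **16** ⇒ a formal [4+2] between the enamine of α-aryl-acetaldehyde **14** and the parent CH2-o-quinone methide generated from sulfone **9**. This one asymmetric step forms C3–C4 and O1–C2, sets C3 and closes the chroman ring.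
- Both aryl halves are 2-prenylresorcinol units. They come from resorcinol by bis-MOM protection and C2 lithiation/prenylation (**5**). The A-ring sulfone is made by three-component hydroxymethylation/sulfinate trapping of **6**. The B-ring acetaldehyde is made by C4 formylation and one-carbon homologation of **5**.
- Ring order: both benzene rings (with both prenyls) are built first, and the heterocycle is formed last, in step 8.

## Route

**Step 1**
Reactants: **1** resorcinol; **2** chloromethyl methyl ether
Product: **3** 1,3-bis(methoxymethoxy)benzene
Conditions: NaH, DMF/THF, 0 °C → rt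
Reagents that add atoms: MOMCl, COCCl
Why: Williamson-type double O-alkylation protects both phenols and provides the directing groups for lithiation.

**Step 2**
Reactants: **3**; **4** prenyl bromide
Product: **5** 2-prenyl-1,3-bis(methoxymethoxy)benzene
Conditions: n-BuLi, THF, 0 °C, 1 h; then CuI (10 mol %), **4**, –20 °C → rt
Reagents that add atoms: prenyl bromide, CC(C)=CCBr
Why: Directed ortho-metalation occurs at C2, between the two OMOM groups, and Cu-catalysed SN2 alkylation gives the linear prenyl group.

**Step 3**
Reactant: **5**
Product: **6** 2-prenylresorcinol (2-(3-methylbut-2-enyl)benzene-1,3-diol)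
Conditions: 3 M HCl, MeOH/THF 1:1, rt → 40 °C
Reagents that add atoms: none
Why: Acidolysis of the aryl MOM acetals; the prenyl group survives these mild conditions.

**Step 4**
Reactants: **6** (2.0 equiv); **7** formaldehyde (paraformaldehyde, 1.0 equiv); **8** sodium p-toluenesulfinate (1.5 equiv)
Product: **9** 2,4-dihydroxy-3-prenylbenzyl p-tolyl sulfone (2-prenyl-4-(tosylmethyl)benzene-1,3-diol)
Conditions: (CH2O)n, **8**, AcOH/H2O 1:1, 40 °C, 12 h
Reagents that add atoms: (CH2O)n, C=O; TolSO2Na, Cc1ccc(cc1)S(=O)[O-].[Na+]
Why: Hydroxymethylation at C4 (equivalent to C6, so only one regioisomer) gives an o/p-quinone methide that is trapped by sulfinate (a Betti-type three-component sulfone formation); excess **6** suppresses bis-functionalisation. The sulfone is a bench-stable quinone methide precursor.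

**Step 5**
Reactants: **5**; **10** N,N-dimethylformamide
Product: **11** 2,4-bis(methoxymethoxy)-3-prenylbenzaldehyde
Conditions: n-BuLi, TMEDA, Et2O, 0 °C, 2 h; then **10**, –78 °C → rt
Reagents that add atoms: DMF, CN(C)C=O
Why: MOM-directed ortho-lithiation at C4/C6 (equivalent) followed by formylation (Bouveault).

**Step 6**
Reactants: **11**; **12** (methoxymethyl)triphenylphosphonium chloride
Product: **13** 1-(2-methoxyvinyl)-2,4-bis(MOMO)-3-prenylbenzene (E/Z)
Conditions: **12** (1.5 equiv), KOtBu (1.5 equiv), THF, 0 °C → rt, 2 h
Reagents that add atoms: ylide precursor, [Cl-].COC[P+](c1ccccc1)(c1ccccc1)c1ccccc1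
Why: Wittig methoxymethylenation is a one-carbon homologation; the aryl ring stays achiral.

**Step 7**
Reactant: **13**
Product: **14** 2-[2,4-bis(MOMO)-3-prenylphenyl]acetaldehyde
Conditions: PPTS (0.3 equiv), acetone/H2O 10:1, 50 °C, 3 h; use crude at once
Reagents that add atoms: water, O
Why: Acid-catalysed enol ether hydrolysis (loss of MeOH) under conditions chosen to leave the aryl MOM ethers intact; the aldehyde is used immediately because α-aryl acetaldehydes are labile.

**Step 8**
Reactants: **9** (1.0 equiv); **14** (1.5 equiv); **15** (R)-2-{bis[3,5-bis(trifluoromethyl)phenyl](trimethylsilyloxy)methyl}pyrrolidine (20 mol %)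
Product: **16** (3R)-3-[2,4-bis(MOMO)-3-prenylphenyl]-8-prenylchroman-2,7-diol (lactol, C2 epimeric mixture)
Conditions: **15**, K2CO3 (2.5 equiv), CH2Cl2, 0 °C → rt, 36 h
Reagents that add atoms: none (the catalyst is not incorporated; sulfinate leaves)
Why: Proposed new method: base deprotonates the phenol of **9** and expels sulfinate to give the unsubstituted CH2 o-quinone methide. The (E)-enamine of **14** with **15** attacks its CH2 terminus on the face opposite the bulky diarylprolinol arm (1,4-conjugate addition) and sets C3. The ortho phenoxide then closes onto the iminium/aldehyde to give the lactol, which locks the stereocentre against α-epimerisation. The closest known reaction is the amine-catalysed formal [4+2] of o-quinone methides with enolisable aldehydes to give chroman-2-ols, extended here to a labile α-aryl acetaldehyde donor and a resorcinol-derived parent quinone methide.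

**Step 9**
Reactant: **16**
Product: **17** (3R)-3-[2,4-bis(MOMO)-3-prenylphenyl]-7-hydroxy-8-prenylchroman
Conditions: Et3SiH (4 equiv), BF3·OEt2 (2 equiv), CH2Cl2, –78 → –20 °C, 1 h
Reagents that add atoms: none (H only)
Why: Lewis-acid ionisation of the lactol to the oxocarbenium followed by hydride capture (Kursanov–Parnes-type ionic reduction) removes the C2–OH; C3 is not involved and is retained.

**Step 10**
Reactant: **17**
Product: **18** Kanzonol X
Conditions: 3 M HCl, MeOH/THF 1:1, rt → 40 °C, 3 h
Reagents that add atoms: none
Why: Acidolysis of the two aryl MOM ethers gives the free triphenol; the stereocentre and the prenyl groups are untouched.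

## Compound list
1 | resorcinol | Oc1cccc(O)c1 | starting material
2 | chloromethyl methyl ether | COCCl | starting material
3 | 1,3-bis(methoxymethoxy)benzene | COCOc1cccc(OCOC)c1 | intermediate
4 | prenyl bromide | CC(C)=CCBr | starting material
5 | 2-prenyl-1,3-bis(MOMO)benzene | CC(C)=CCc1c(OCOC)cccc1OCOC | intermediate
6 | 2-prenylresorcinol | CC(C)=CCc1c(O)cccc1O | intermediate
7 | formaldehyde | C=O | starting material
8 | sodium p-toluenesulfinate | Cc1ccc(cc1)S(=O)[O-].[Na+] | starting material
9 | 2,4-dihydroxy-3-prenylbenzyl p-tolyl sulfone | CC(C)=CCc1c(O)ccc(CS(=O)(=O)c2ccc(C)cc2)c1O | intermediate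
10 | N,N-dimethylformamide | CN(C)C=O | starting material
11 | 2,4-bis(MOMO)-3-prenylbenzaldehyde | O=Cc1ccc(OCOC)c(CC=C(C)C)c1OCOC | intermediate
12 | (methoxymethyl)triphenylphosphonium chloride | [Cl-].COC[P+](c1ccccc1)(c1ccccc1)c1ccccc1 | starting material
13 | aryl methyl enol ether (E/Z) | COC=Cc1ccc(OCOC)c(CC=C(C)C)c1OCOC | intermediate
14 | 2-[2,4-bis(MOMO)-3-prenylphenyl]acetaldehyde | O=CCc1ccc(OCOC)c(CC=C(C)C)c1OCOC | intermediate
15 | (R)-diarylprolinol TMS ether (organocatalyst, not incorporated) | C[Si](C)(C)OC(c1cc(C(F)(F)F)cc(C(F)(F)F)c1)(c1cc(C(F)(F)F)cc(C(F)(F)F)c1)[C@H]1CCCN1 | starting material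
16 | (3R)-lactol | CC(C)=CCc1c(OCOC)ccc([C@@H]2C(O)Oc3c(ccc(O)c3CC=C(C)C)C2)c1OCOC | intermediate
17 | (3R)-bis-MOM isoflavan | CC(C)=CCc1c(OCOC)ccc([C@@H]2COc3c(ccc(O)c3CC=C(C)C)C2)c1OCOC | intermediate
18 | Kanzonol X | CC(C)=CCc1c(O)ccc([C@@H]2COc3c(ccc(O)c3CC=C(C)C)C2)c1O | target

**Total steps:** 10. **Longest linear sequence:** 8 (resorcinol **1** → **3** → **5** → **11** → **13** → **14** → **16** → **17** → **18**). The sulfone branch (**1** → **3** → **5** → **6** → **9**) is shorter and joins at step 8.

## Three steps most likely to fail
1. **Step 8 (proposed new step).** Risks are low reactivity, racemisation of the α-aryl acetaldehyde enamine/aldehyde, competing p-quinone methide formation, and the wrong catalyst sense.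
   Fallback: change to isothiourea Lewis-base catalysis. Oxidise **14** (Pinnick, 2-methyl-2-butene scavenger) to the arylacetic acid and make its p-nitrophenyl ester. Run the known (2S,3R)-HyperBTM-catalysed Michael addition–lactonisation with the quinone methide from **9** to give the 3-aryl-dihydrocoumarin. Reduce this with DIBAL-H to lactol **16**, which rejoins the route at step 9.
2. **Step 5.** Lithiation at C4 may compete with lateral deprotonation of the prenyl CH2, and the yield may be low.
   Fallback: use electrophilic formylation instead. Vilsmeier–Haack formylation (POCl3/DMF) of free **6** gives 2,4-dihydroxy-3-prenylbenzaldehyde, and bis-MOM protection (MOMCl, iPr2NEt) then gives **11**.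
3. **Step 9.** BF3 may partly cleave the aryl MOM ethers or attack the prenyl alkenes, or the ring-opened aldehyde may epimerise.
   Fallback: avoid ionic reduction. Open lactol **16** with NaBH4 (MeOH, 0 °C) to the 1,3-diol, then close O1–C2 by intramolecular Mitsunobu (PPh3, DIAD) to give **17**.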